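A direct plan would build the γ-lactone first on a linear chain, close an eight-membered ether A2 by Williamson etherification of hydroxy allylic chloride A1, and then form the furanone and the ten-membered ring together by oxonium ylide formation and [2,3]-shift of diazoketone A3; the C8 oxygen would come last, through ketone A4.
Its weak steps would be:
- the etherification A1 → A2, an eight-membered closure that fights entropy and transannular strain and needs high dilution;
- the oxidative cleavage to A4 and its reduction, a late redox detour that sets C8 by reagent control on a flexible ring, next to a β-alkoxy ketone that can eliminate;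
- the run-up of about fourteen linear steps, many of them protecting-group and oxidation-state changes, before the key step.

**Retrosynthetic overview**
The target is cut at the C6–C7 bond and the O6–C12 bond. One chromium-mediated allylation–lactonisation of seco aldehyde 17 would close both the ten-membered carbocycle (C1–C10) and the trans-fused γ-lactone (C6, C7, C11, C12, O). The 3(2H)-furanone (O, C3, C2, C1, C10) is already in place and C8 steers the new centres C6 and C7.
Ring order: furanone first (acetylide opening of lactone 9 by alkyne 5, then gold-catalysed 5-endo-dig closure), then carbocycle and lactone together; no eight-membered ether is ever closed.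
C8 and C10 come from the L-glutamic acid-derived lactone 6 (C8 from the pool, C10 by anti hydroxylation of its enolate), and C4 from a catalytic conjugate alkynylation of crotonaldehyde.
The C8 oxygen is carried from the start, so there is no late oxidation or reduction at C8; C11 is set in the last step by conjugate reduction. The route is convergent: 15 steps, longest linear sequence 13.

Key step: step 12

Assumption: the (R)-DTBM-SEGPHOS/rhodium catalyst is taken to give the (S)-aldehyde 3; should the sense of induction be the opposite, the (S)-ligand would be used and nothing else would change.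

**Route**

Step 1
Reactants: 1 (E)-but-2-enal; 2 ethynyltriisopropylsilane
Product: 4 [(3S)-5,5-dimethoxy-3-methylpent-1-yn-1-yl]triisopropylsilane, via alkynyl aldehyde 3 (not isolated)
Conditions: [Rh(OAc)(C2H4)2]2 (2.5 mol%), (R)-DTBM-SEGPHOS (6 mol%), MeOH, 40 °C; then HC(OMe)3, p-TsOH (cat.), rt
Reagents that add atoms: trimethyl orthoformate COC(OC)OC; methanol CO
Why: Rhodium-catalysed asymmetric conjugate alkynylation of an enal (the bulky silyl group and ligand suppress alkyne dimerisation and 1,2-addition) should set C4 (S) under ligand control, and acetalisation in the same methanol solution masks the C6 aldehyde for the organolithium step.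

Step 2
Reactants: 4 [(3S)-5,5-dimethoxy-3-methylpent-1-yn-1-yl]triisopropylsilane
Product: 5 (3S)-5,5-dimethoxy-3-methylpent-1-yne
Conditions: Bu4NF, THF, 0 °C to rt
Reagents that add atoms: none
Why: Fluoride-induced protodesilylation of the alkynylsilane frees the terminal alkyne without touching the acetal or the propargylic stereocentre.

Step 3
Reactants: 6 (5S)-5-(hydroxymethyl)dihydrofuran-2(3H)-one
Product: 7 (5S)-5-{[(triethylsilyl)oxy]methyl}dihydrofuran-2(3H)-one
Conditions: Et3SiCl, imidazole, CH2Cl2, 0 °C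
Reagents that add atoms: chlorotriethylsilane CC[Si](Cl)(CC)CC
Why: Silylation of the primary alcohol gives an ether that survives the enolate steps and can later be oxidised directly to the C7 aldehyde.

Step 4
Reactants: 7 (5S)-5-{[(triethylsilyl)oxy]methyl}dihydrofuran-2(3H)-one
Product: 8 (5S)-3-methyl-5-{[(triethylsilyl)oxy]methyl}dihydrofuran-2(3H)-one (C3 epimers)
Conditions: LiN(iPr)2, THF, −78 °C; MeI, −78 to −40 °C
Reagents that add atoms: iodomethane CI
Why: Lactone enolate alkylation brings in C14, and the configuration formed here does not matter because the centre is enolised again in the next step.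

Step 5
Reactants: 8 (5S)-3-methyl-5-{[(triethylsilyl)oxy]methyl}dihydrofuran-2(3H)-one
Product: 9 (3R,5S)-3-hydroxy-3-methyl-5-{[(triethylsilyl)oxy]methyl}dihydrofuran-2(3H)-one
Conditions: KN(SiMe3)2, THF, −78 °C; 3-phenyl-2-(phenylsulfonyl)oxaziridine, −78 °C; sat. aq. NH4Cl
Reagents that add atoms: 3-phenyl-2-(phenylsulfonyl)oxaziridine O=S(=O)(c1ccccc1)N1OC1c1ccccc1
Why: Davis hydroxylation of the tetrasubstituted lactone enolate should occur anti to the silyloxymethyl arm on C8, so the hydroxyl enters trans to it and sets the quaternary C10 (R) by 1,3-induction across the five-membered ring.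

Step 6
Reactants: 5 (3S)-5,5-dimethoxy-3-methylpent-1-yne; 9 (3R,5S)-3-hydroxy-3-methyl-5-{[(triethylsilyl)oxy]methyl}dihydrofuran-2(3H)-one
Product: 11 (2R)-5-[(2S)-4,4-dimethoxybutan-2-yl]-2-{(2S)-2-hydroxy-3-[(triethylsilyl)oxy]propyl}-2-methylfuran-3(2H)-one, via hydroxy ynone 10 (not isolated)
Conditions: 5 (2.4 equiv), n-BuLi (2.3 equiv), THF, −78 °C; 9, −78 to −30 °C; sat. aq. NH4Cl; crude 10, (Ph3P)AuNTf2 (3 mol%), toluene, rt
Reagents that add atoms: none
Why: The lithium acetylide opens the lactone once (the first equivalent only deprotonates the tertiary hydroxyl and the tetrahedral alkoxide resists a second addition), and monovalent gold then activates the ynone for 5-endo-dig attack of the C10 hydroxyl on C3, which closes the 3(2H)-furanone under neutral conditions that spare the C4 centre and the acetal.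

Step 7
Reactants: 11 (2R)-5-[(2S)-4,4-dimethoxybutan-2-yl]-2-{(2S)-2-hydroxy-3-[(triethylsilyl)oxy]propyl}-2-methylfuran-3(2H)-one
Product: 12 (2R)-2-{(2S)-2-[(tert-butyldimethylsilyl)oxy]-3-[(triethylsilyl)oxy]propyl}-5-[(2S)-4,4-dimethoxybutan-2-yl]-2-methylfuran-3(2H)-one
Conditions: TBSCl, imidazole, DMF, rt
Reagents that add atoms: tert-butyldimethylsilyl chloride CC(C)(C)[Si](C)(C)Cl
Why: Silylation of the only free hydroxyl protects O8 through the organochromium step, where an ester at this position would risk 1,4-elimination.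

Step 8
Reactants: 12 (2R)-2-{(2S)-2-[(tert-butyldimethylsilyl)oxy]-3-[(triethylsilyl)oxy]propyl}-5-[(2S)-4,4-dimethoxybutan-2-yl]-2-methylfuran-3(2H)-one
Product: 13 (2S)-2-[(tert-butyldimethylsilyl)oxy]-3-{(2R)-5-[(2S)-4,4-dimethoxybutan-2-yl]-2-methyl-3-oxo-2,3-dihydrofuran-2-yl}propanal
Conditions: (COCl)2, DMSO, CH2Cl2, −78 to −30 °C; Et3N, −78 to 0 °C
Reagents that add atoms: none
Why: Under Swern conditions a primary triethylsilyl ether is cleaved by the chlorosulfonium salt and oxidised in the same flask while the secondary tert-butyldimethylsilyl ether is inert, which gives the α-silyloxy aldehyde without a separate deprotection.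

Step 9
Reactants: 13 (2S)-2-[(tert-butyldimethylsilyl)oxy]-3-{(2R)-5-[(2S)-4,4-dimethoxybutan-2-yl]-2-methyl-3-oxo-2,3-dihydrofuran-2-yl}propanal
Product: 14 methyl (4S)-4-[(tert-butyldimethylsilyl)oxy]-5-{(2R)-5-[(2S)-4,4-dimethoxybutan-2-yl]-2-methyl-3-oxo-2,3-dihydrofuran-2-yl}-3-hydroxy-2-methylidenepentanoate (C3 epimers)
Conditions: methyl acrylate (10 equiv), DABCO (1 equiv), dioxane/H2O 1:1, rt
Reagents that add atoms: methyl acrylate C=CC(=O)OC
Why: The Morita–Baylis–Hillman reaction of the activated α-silyloxy aldehyde attaches C11, C12 and C13, and the new carbinol centre at C7 is lost again in step 11, so its configuration does not matter.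

Step 10
Reactants: 14 methyl (4S)-4-[(tert-butyldimethylsilyl)oxy]-5-{(2R)-5-[(2S)-4,4-dimethoxybutan-2-yl]-2-methyl-3-oxo-2,3-dihydrofuran-2-yl}-3-hydroxy-2-methylidenepentanoate
Product: 15 methyl (4S)-4-[(tert-butyldimethylsilyl)oxy]-3-hydroxy-5-{(2R)-2-methyl-3-oxo-5-[(2S)-4-oxobutan-2-yl]-2,3-dihydrofuran-2-yl}-2-methylidenepentanoate (C3 epimers)
Conditions: PPTS (cat.), acetone/H2O 10:1, 45 °C
Reagents that add atoms: water O
Why: Mild acid hydrolysis of the dimethyl acetal frees the C6 aldehyde while the secondary silyl ether, the allylic alcohol and the furanone tolerate pyridinium acid.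

Step 11
Reactants: 15 methyl (4S)-4-[(tert-butyldimethylsilyl)oxy]-3-hydroxy-5-{(2R)-2-methyl-3-oxo-5-[(2S)-4-oxobutan-2-yl]-2,3-dihydrofuran-2-yl}-2-methylidenepentanoate
Product: 17 methyl (2Z,4S)-2-(bromomethyl)-4-[(tert-butyldimethylsilyl)oxy]-5-{(2R)-2-methyl-3-oxo-5-[(2S)-4-oxobutan-2-yl]-2,3-dihydrofuran-2-yl}pent-2-enoate, via allylic mesylate 16 (not isolated)
Conditions: MsCl, Et3N, CH2Cl2, −40 to 0 °C; then LiBr, THF, 0 °C to rt
Reagents that add atoms: lithium bromide [Li+].[Br-]
Why: Mesylation followed by SN2′ displacement with bromide transposes the allyl unit to the thermodynamically preferred (Z)-2-(bromomethyl)enoate, and because no electrophilic bromine is used the electron-rich C2 of the furanone is not halogenated.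

Step 12
Reactants: 17 methyl (2Z,4S)-2-(bromomethyl)-4-[(tert-butyldimethylsilyl)oxy]-5-{(2R)-2-methyl-3-oxo-5-[(2S)-4-oxobutan-2-yl]-2,3-dihydrofuran-2-yl}pent-2-enoate
Product: 20 (4S,6R,7S,8S,10R)-8-[(tert-butyldimethylsilyl)oxy]-3,10-epoxy-1-oxogermacra-2,11(13)-dien-12,6-olide, via allylchromium species 18 (not isolated), via macrocyclic hydroxy ester 19 (not isolated)
Conditions: CrCl2 (10 equiv), THF/DMF 4:1, 0.003 M, 17 added by syringe pump over 10 h, rt; sat. aq. NH4Cl; PPTS (cat.), CH2Cl2, rt to complete lactonisation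
Reagents that add atoms: none
Why: Two equivalents of CrCl2 reduce the allylic C–Br bond of 17 to the trivalent allylchromium 18, which adds through its γ-carbon C7 (SE2′) to the C6 aldehyde in a closed six-membered Zimmerman–Traxler transition state, and the chromium alkoxide of 19 then attacks the neighbouring methyl ester. The closest known reaction type is the intramolecular Nozaki–Hiyama (Barbier) allylation of ω-formyl 2-(bromomethyl)alk-2-enoates, which has been used to close the ten-membered carbocycle of germacranolides together with their α-methylene lactone. Ring closures: the ten-membered carbocycle closes by C6–C7 bond formation (carbonyl allylation, the chain being held in a U-shape by the C3–O–C10 furanone bridge), and the γ-lactone closes by 5-exo-trig acyl substitution of O6 on C12. C7 is controlled by C8: allylic 1,3-strain keeps C8–H in the plane of the allyl unit, the silyloxy group takes the outside position anti to the forming bond, and the aldehyde, delivered through the C9 arm, adds to the other face, which puts C11 trans to O8 across the ring (7S). C6 should follow from the chair transition state of the equilibrated allylchromium with C5 and C8 both equatorial, which gives the 6,7-anti adduct and hence the trans-fused lactone (6R), the sense found in chromium-mediated closures of related ten-membered lactones. The step needs ring closure to outrun oligomerisation and 1,4-elimination of the C8 oxygen, which high dilution, slow addition and the poor leaving-group ability of the silyl ether should secure, while the furanone and the ester are inert to divalent chromium.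

Step 13
Reactants: 20 (4S,6R,7S,8S,10R)-8-[(tert-butyldimethylsilyl)oxy]-3,10-epoxy-1-oxogermacra-2,11(13)-dien-12,6-olide
Product: 21 (4S,6R,7R,8S,10R)-3,10-epoxy-8-hydroxy-1-oxogermacra-2,11(13)-dien-12,6-olide
Conditions: HF·pyridine, pyridine, THF, 0 °C to rt
Reagents that add atoms: none
Why: Buffered acidic fluoride removes the silyl ether without forming an alkoxide at O8, which avoids translactonisation to the 8,12-olide.

Step 14
Reactants: 21 (4S,6R,7R,8S,10R)-3,10-epoxy-8-hydroxy-1-oxogermacra-2,11(13)-dien-12,6-olide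
Product: 22 (4S,6R,7S,8S,10R)-3,10-epoxy-8-[(E)-2-methylbut-2-enoyloxy]-1-oxogermacra-2,11(13)-dien-12,6-olide
Conditions: (E)-2-methylbut-2-enoyl chloride, pyridine, DMAP (cat.), CH2Cl2, 0 °C to rt
Reagents that add atoms: (E)-2-methylbut-2-enoyl chloride C/C=C(\C)C(=O)Cl
Why: DMAP-catalysed acylation esterifies the C8 hydroxyl with retention, and the stable E (tiglate) geometry is kept.

Step 15
Reactants: 22 (4S,6R,7S,8S,10R)-3,10-epoxy-8-[(E)-2-methylbut-2-enoyloxy]-1-oxogermacra-2,11(13)-dien-12,6-olide
Product: 23 (4S,6R,7S,8S,10R,11S)-3,10-epoxy-8-[(E)-2-methylbut-2-enoyloxy]-1-oxogermacr-2-en-12,6-olide (target)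
Conditions: NaBH4 (1.5 equiv), THF/MeOH, −20 to 0 °C; AcOH quench
Reagents that add atoms: none
Why: Borohydride adds conjugately to the exocyclic α-methylene lactone, by far the most electrophilic acceptor (the tiglate is trisubstituted and the furanone carbonyl is a hindered vinylogous ester), and protonation of the lactone enolate in methanol anti to the C5 branch should give the all-trans lactone with the C11 methyl trans to C8 (11S), the sense known for borohydride reductions of trans-6,12-olides and also the thermodynamic one.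

**Compound list**

1 | (E)-but-2-enal (crotonaldehyde) | C/C=C/C=O | starting material
2 | ethynyltriisopropylsilane | C#C[Si](C(C)C)(C(C)C)C(C)C | starting material
3 | (3S)-3-methyl-5-(triisopropylsilyl)pent-4-ynal | CC(C)[Si](C(C)C)(C(C)C)C#C[C@@H](C)CC=O | intermediate (not isolated)
4 | [(3S)-5,5-dimethoxy-3-methylpent-1-yn-1-yl]triisopropylsilane | CC(C)[Si](C(C)C)(C(C)C)C#C[C@@H](C)CC(OC)OC | intermediate
5 | (3S)-5,5-dimethoxy-3-methylpent-1-yne | C#C[C@@H](C)CC(OC)OC | intermediate
6 | (5S)-5-(hydroxymethyl)dihydrofuran-2(3H)-one | OC[C@@H]1CCC(=O)O1 | starting material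
7 | (5S)-5-{[(triethylsilyl)oxy]methyl}dihydrofuran-2(3H)-one | CC[Si](CC)(CC)OC[C@@H]1CCC(=O)O1 | intermediate
8 | (5S)-3-methyl-5-{[(triethylsilyl)oxy]methyl}dihydrofuran-2(3H)-one (C3 epimers) | CC[Si](CC)(CC)OC[C@@H]1CC(C)C(=O)O1 | intermediate
9 | (3R,5S)-3-hydroxy-3-methyl-5-{[(triethylsilyl)oxy]methyl}dihydrofuran-2(3H)-one (hydroxyl trans to the C5 arm) | CC[Si](CC)(CC)OC[C@@H]1C[C@@](C)(O)C(=O)O1 | intermediate
10 | (2S,4R,8S)-2,4-dihydroxy-10,10-dimethoxy-4,8-dimethyl-1-[(triethylsilyl)oxy]dec-6-yn-5-one | CC[Si](CC)(CC)OC[C@@H](O)C[C@@](C)(O)C(=O)C#C[C@@H](C)CC(OC)OC | intermediate (not isolated)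
11 | (2R)-5-[(2S)-4,4-dimethoxybutan-2-yl]-2-{(2S)-2-hydroxy-3-[(triethylsilyl)oxy]propyl}-2-methylfuran-3(2H)-one | CC[Si](CC)(CC)OC[C@@H](O)C[C@@]1(C)OC(=CC1=O)[C@@H](C)CC(OC)OC | intermediate
12 | (2R)-2-{(2S)-2-[(tert-butyldimethylsilyl)oxy]-3-[(triethylsilyl)oxy]propyl}-5-[(2S)-4,4-dimethoxybutan-2-yl]-2-methylfuran-3(2H)-one | CC[Si](CC)(CC)OC[C@@H](O[Si](C)(C)C(C)(C)C)C[C@@]1(C)OC(=CC1=O)[C@@H](C)CC(OC)OC | intermediate
13 | (2S)-2-[(tert-butyldimethylsilyl)oxy]-3-{(2R)-5-[(2S)-4,4-dimethoxybutan-2-yl]-2-methyl-3-oxo-2,3-dihydrofuran-2-yl}propanal | O=C[C@@H](O[Si](C)(C)C(C)(C)C)C[C@@]1(C)OC(=CC1=O)[C@@H](C)CC(OC)OC | intermediate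
14 | methyl (4S)-4-[(tert-butyldimethylsilyl)oxy]-5-{(2R)-5-[(2S)-4,4-dimethoxybutan-2-yl]-2-methyl-3-oxo-2,3-dihydrofuran-2-yl}-3-hydroxy-2-methylidenepentanoate (C3 epimers) | C=C(C(=O)OC)C(O)[C@@H](O[Si](C)(C)C(C)(C)C)C[C@@]1(C)OC(=CC1=O)[C@@H](C)CC(OC)OC | intermediate
15 | methyl (4S)-4-[(tert-butyldimethylsilyl)oxy]-3-hydroxy-5-{(2R)-2-methyl-3-oxo-5-[(2S)-4-oxobutan-2-yl]-2,3-dihydrofuran-2-yl}-2-methylidenepentanoate (C3 epimers) | C=C(C(=O)OC)C(O)[C@@H](O[Si](C)(C)C(C)(C)C)C[C@@]1(C)OC(=CC1=O)[C@@H](C)CC=O | intermediate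
16 | 3-O-methanesulfonate of 15 | C=C(C(=O)OC)C(OS(C)(=O)=O)[C@@H](O[Si](C)(C)C(C)(C)C)C[C@@]1(C)OC(=CC1=O)[C@@H](C)CC=O | intermediate (not isolated)
17 | methyl (2Z,4S)-2-(bromomethyl)-4-[(tert-butyldimethylsilyl)oxy]-5-{(2R)-2-methyl-3-oxo-5-[(2S)-4-oxobutan-2-yl]-2,3-dihydrofuran-2-yl}pent-2-enoate | BrC/C(C(=O)OC)=C\[C@@H](O[Si](C)(C)C(C)(C)C)C[C@@]1(C)OC(=CC1=O)[C@@H](C)CC=O | intermediate
18 | allylchromium dichloride from 17 (trivalent chromium on C13 in place of bromine) | Cl[Cr](Cl)C/C(C(=O)OC)=C\[C@@H](O[Si](C)(C)C(C)(C)C)C[C@@]1(C)OC(=CC1=O)[C@@H](C)CC=O | intermediate (not isolated)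
19 | methyl (4S,6R,7S,8S,10R)-8-[(tert-butyldimethylsilyl)oxy]-3,10-epoxy-6-hydroxy-1-oxogermacra-2,11(13)-dien-12-oate (formed as its chromium alkoxide) | CC(C)(C)[Si](C)(C)O[C@H]1C[C@@]2(C)OC(=CC2=O)[C@@H](C)C[C@@H](O)[C@@H]1C(=C)C(=O)OC | intermediate (not isolated)
20 | (4S,6R,7S,8S,10R)-8-[(tert-butyldimethylsilyl)oxy]-3,10-epoxy-1-oxogermacra-2,11(13)-dien-12,6-olide | CC(C)(C)[Si](C)(C)O[C@H]1C[C@@]2(C)OC(=CC2=O)[C@@H](C)C[C@H]2OC(=O)C(=C)[C@H]12 | intermediate
21 | (4S,6R,7R,8S,10R)-3,10-epoxy-8-hydroxy-1-oxogermacra-2,11(13)-dien-12,6-olide | O[C@H]1C[C@@]2(C)OC(=CC2=O)[C@@H](C)C[C@H]2OC(=O)C(=C)[C@H]12 | intermediate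
22 | (4S,6R,7S,8S,10R)-3,10-epoxy-8-[(E)-2-methylbut-2-enoyloxy]-1-oxogermacra-2,11(13)-dien-12,6-olide | C/C=C(\C)C(=O)O[C@H]1C[C@@]2(C)OC(=CC2=O)[C@@H](C)C[C@H]2OC(=O)C(=C)[C@H]12 | intermediate
23 | (4S,6R,7S,8S,10R,11S)-3,10-epoxy-8-[(E)-2-methylbut-2-enoyloxy]-1-oxogermacr-2-en-12,6-olide | C/C=C(\C)C(=O)O[C@H]1C[C@@]2(C)OC(=CC2=O)[C@@H](C)C[C@H]2OC(=O)[C@@H](C)[C@H]12 | target

**Step count and risks**

Total step count: 15. Longest linear sequence: 13 (steps 3 to 15; the alkyne branch, steps 1 and 2, joins at step 6).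

The three steps most likely to fail:

Step 12. The closure could suffer from oligomerisation, from 1,4-elimination of the C8 oxygen, or most probably from poor control of the aldehyde face, which would give the 6,7-syn adduct. The fallback sets out from 17 and comes back at 20. The closure would be accepted as it comes, and the cis-fused 6-epi macrolide F1 would be opened with LiOH in THF/H2O at 0 °C to the 6-epi hydroxy acid F2. F2 would then be relactonised under Mitsunobu conditions (PPh3, DIAD, THF), which displaces the activated C6 hydroxyl by the carboxylate with inversion and gives the trans-fused lactone 20.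

Step 6. The acetylide addition to the hindered α-oxido lactone could stall or over-add, or the ynone could isomerise toward an allenone with loss of the C4 configuration before the gold step. The fallback sets out from 9 and comes back at 12. Aminolysis with MeNH(OMe)·HCl and Me3Al would open the lactone to the dihydroxy Weinreb amide F3. Selective silylation of the secondary hydroxyl (TBSCl, imidazole) would give the mono-silylated Weinreb amide F4. The lithium acetylide of 5 would add once to the chelated amide to give the hydroxy ynone F5, and (Ph3P)AuNTf2 would close the furanone to give 12.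

Step 9. The Morita–Baylis–Hillman reaction could be slow on the hindered aldehyde, and the long contact with amine base could epimerise C8. The fallback sets out from 13 and comes back at 14. The lithium enolate of methyl 3-(dimethylamino)propanoate (LiN(iPr)2, THF, −78 °C) would add to the aldehyde within minutes to give the β-(dimethylamino) aldol adduct F6. N-Methylation with MeI and elimination with DBU would then give the same α-methylidene β-hydroxy ester 14.

Further compounds
F1 | step 12 | (4S,6S,7S,8S,10R)-8-[(tert-butyldimethylsilyl)oxy]-3,10-epoxy-1-oxogermacra-2,11(13)-dien-12,6-olide (cis-fused 6-epimer of 20) | CC(C)(C)[Si](C)(C)O[C@H]1C[C@@]2(C)OC(=CC2=O)[C@@H](C)C[C@@H]2OC(=O)C(=C)[C@H]12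
F2 | step 12 | (4S,6S,7S,8S,10R)-8-[(tert-butyldimethylsilyl)oxy]-3,10-epoxy-6-hydroxy-1-oxogermacra-2,11(13)-dien-12-oic acid | CC(C)(C)[Si](C)(C)O[C@H]1C[C@@]2(C)OC(=CC2=O)[C@@H](C)C[C@H](O)[C@@H]1C(=C)C(=O)O
F3 | step 6 | (2R,4S)-2,4-dihydroxy-N-methoxy-N,2-dimethyl-5-[(triethylsilyl)oxy]pentanamide | CC[Si](CC)(CC)OC[C@@H](O)C[C@@](C)(O)C(=O)N(C)OC
F4 | step 6 | (2R,4S)-4-[(tert-butyldimethylsilyl)oxy]-2-hydroxy-N-methoxy-N,2-dimethyl-5-[(triethylsilyl)oxy]pentanamide | CC[Si](CC)(CC)OC[C@@H](O[Si](C)(C)C(C)(C)C)C[C@@](C)(O)C(=O)N(C)OC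
F5 | step 6 | (2S,4R,8S)-2-[(tert-butyldimethylsilyl)oxy]-4-hydroxy-10,10-dimethoxy-4,8-dimethyl-1-[(triethylsilyl)oxy]dec-6-yn-5-one | CC[Si](CC)(CC)OC[C@@H](O[Si](C)(C)C(C)(C)C)C[C@@](C)(O)C(=O)C#C[C@@H](C)CC(OC)OC
F6 | step 9 | methyl (4S)-4-[(tert-butyldimethylsilyl)oxy]-5-{(2R)-5-[(2S)-4,4-dimethoxybutan-2-yl]-2-methyl-3-oxo-2,3-dihydrofuran-2-yl}-2-[(dimethylamino)methyl]-3-hydroxypentanoate (C2 and C3 epimers) | CN(C)CC(C(=O)OC)C(O)[C@@H](O[Si](C)(C)C(C)(C)C)C[C@@]1(C)OC(=CC1=O)[C@@H](C)CC(OC)OC
A1 | direct plan | hydroxy allylic chloride: (3S,4R,5R)-4-(3-chloroprop-1-en-2-yl)-5-[(2S,3R)-3-hydroxy-5-[(4-methoxybenzyl)oxy]-2-methylpentyl]-3-methyldihydrofuran-2(3H)-one | O[C@H](CCOCc1ccc(OC)cc1)[C@@H](C)C[C@H]1OC(=O)[C@@H](C)[C@@H]1C(=C)CCl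
A2 | direct plan | methyleneoxocane lactone (eight-membered allyl ether trans-fused to the 11-methyl γ-lactone, CH2CH2OPMB on C3) | C=C1CO[C@H](CCOCc2ccc(OC)cc2)[C@@H](C)C[C@H]2OC(=O)[C@@H](C)[C@H]12
A3 | direct plan | diazoethyl ketone of the methyleneoxocane lactone | C=C1CO[C@H](CC(=O)C(C)=[N+]=[N-])[C@@H](C)C[C@H]2OC(=O)[C@@H](C)[C@H]12
A4 | direct plan | (4S,6R,7S,10R,11S)-3,10-epoxy-1,8-dioxogermacr-2-en-12,6-olide (C8 ketone) | O=C1C[C@@]2(C)OC(=CC2=O)[C@@H](C)C[C@H]2OC(=O)[C@@H](C)[C@H]12
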